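All runs were computed on assumed constants; noise was put on by code.

How much target stands in this flask at 20 min, and which move still adds to it?

| setting | Tuesday's | Saturday's | flask |
|---|---|---|---|
| solid substrate | 0.050 M | 0.050 M | 0.050 M |
| partner | 2 equiv | 2 equiv | 2.00 equiv |
| temperature | 110 °C | 105 °C | 110 °C |
| remark | the very flask that is asked about, followed so far | run made earlier |  |
| time |  |  | 20 min |

| run | time / min | target / % | solid substrate / % |
|---|---|---|---|
| Tuesday's | 3.00 | 42.0 | 0.2 |
| Tuesday's | 6.00 | 36.1 | 0.3 |
| Tuesday's | 8.00 | 33.6 | 0 |
| Tuesday's | 12.0 | 30.0 | 0 |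
| Tuesday's | 15.0 | 28.5 | 0 |
| Tuesday's | 20.0 | 27.3 | 0.1 |
| Saturday's | 3.00 | 43.4 | 0 |
| Saturday's | 6.00 | 38.4 | 0 |
| Saturday's | 8.00 | 35.5 | 0 |
| Saturday's | 12.0 | 31.1 | 0.2 |
| Saturday's | 15.0 | 28.6 | 0.1 |
| Saturday's | 20.0 | 26.6 | 0 |

(readings scatter by 0.3 percentage points)

- maple: change nothing and wait 20 min more
- ash: at 20 min raise the temperature by 20 K, then wait 20 min
- oak: at 20 min add partner, 50.0 % of the amount charged, then wait 20 min

1. target, in percent of the solid substrate first charged, at 20 min
2. which option adds most target ("none" when 2 percentage points or less is all one gets) (maple / ash / oak / none)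
3. target present, in percent of the solid substrate first charged, after ash
4. target present, in percent of the solid substrate first charged, after oak

- what is added takes up no volume worth counting
- at the start none of the solid substrate is in solution
- a reading or a percentage of target counts all its forms, free or not

At the bench, with partner charged at 2 equiv, we would call the loss of target pseudo-first-order and expect the drops in equal windows to stand as the target levels at their start. In Tuesday's run, which is this flask, the windows of 5.00 min starting at 3.00 min and at 15.0 min lose 8.4 percentage points and 1.2 points. That is a ratio of 7.00, while the levels stand at a ratio of 1.47. The drop therefore shrinks faster than the counted target, and the rule stops here. Counted c(target) does not follow first order in these readings, so we take the gap between target and a plateau as the first-order quantity. The ratio of drops and their lag give 4.27 min as the gap half-life, the time in which that gap halves.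

For Tuesday's flask, our answer to "now" is the reading itself, 27.3 %. The gap half-life leaves 0.96 points still to fall, so maple ends near 26.3 %. The same reckoning on Saturday's run gives 6.05 min and a plateau of 24.0 %, lower than Tuesday's. A straight line through these two scattered plateaus puts ash near 35.7 %, a poor figure, but its gain of 8.4 points is more than the margin. Both runs were charged with 2 equiv of partner, so for oak we have a guess and no reading: it ends beside maple. We choose ash.

The forecast, reading the plateau as a “reversible, exothermic loss of target”, gives 27.2 %, best ash, 30 % after ash, below our 35.7 %, and 20 % after oak, below our guess of 26.3 %.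

The flask gives 27.3 %, and ash is best, reaching 33.6 %, a gain of 6.3 points; oak reaches 26.7 %. Maple and oak change target by the same −0.65 points. Our gap half-life left 0.96 points to fall, and under maple the flask falls 0.65 points.

    solid substrate ⇌ dissolved substrate, rate k1*(cs1 - [dissolved substrate]) while solid is left; crystals form when [dissolved substrate] > cs1 (solubility = 18.0 mM, k = 0.0350 s⁻¹)
    dissolved substrate + partner → target (k = 0.380 L mol⁻¹ s⁻¹, Ea = 55.0 kJ mol⁻¹)
    2 dissolved substrate → side product (k = 2.20 L mol⁻¹ s⁻¹, Ea = 73.0 kJ mol⁻¹)
    solid product ⇌ target, rate k4*(cs4 - [target]) while solid is left; crystals form when [target] > cs4 (solubility = 6.00 mM, k = 0.160 s⁻¹)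
    target ⇌ isomer of the product (K = 2.50, k = 0.00830 s⁻¹, Ea = 95.0 kJ mol⁻¹, ΔH = −17.0 kJ mol⁻¹)
    (constants at 110 °C)

In the neighbour flask with 5.00 equiv of partner, if the gap half-life holds, 20 min is 4.68 half-lives, leaving 3.89 % of the gap. That flask computes to 53.6 % target, with isomer of the product at 29.4 %, against 29.3 % in our flask.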